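**Assumption:** the SMILES defines the target (5Z, 7R, 11E, 15E). Compounds 1, 3, 8, 11 and 16 (as a THF solution) are taken as commercial.

## Structural features

Psammocinin A1 is a linear C25 furanosesterterpenoid. Numbering used throughout: lactone O1, C2 (C=O), C3 (bears CH3), C4 (ring CH), C5; chain C6 to C18; the 3-furyl ring sits on C18. An α-methyl-γ-ylidenebutenolide is joined through the exocyclic Z C5=C6 bond to the chain, whose first sp3 carbon, C7 (R; H, CH3), is the only stereocentre. The chain continues C8H2–C9H2, ketone C10 conjugated to the E C11(CH3)=C12 bond, C13H2–C14H2, the E C15(CH3)=C16 bond and C17H2–C18H2. C7–H is the ε-hydrogen of a doubly vinylogous lactone: its removal gives an aromatic 2-furanolate, so the stereocentre is base-labile once the ylidene is in place. Fragile groups are the 3-alkylfuran (acid, electrophilic oxidants), the enol lactone (nucleophiles, strong base) and the enone. The C10–C18 segment is a geranyl unit oxidised at its E-methyl group (C10) and bound to a 3-furylmethyl carbon, so that half maps on to cheap terpenes with the C15=C16 geometry already set. The real difficulty is concentrated in C5–C8: the Z-ylidene, the lone labile stereocentre beside it, and the bond that ties this unit to the terpenoid half. The key step exploits two facts: the C5=C6–C7 unit is the ε-adduct of a 5-propenyl-2-oxyfuran (a trienolate whose terminus is C7), and C8–C9–C10 is the β-carbon, α-carbon and carbonyl of a vinyl ketone.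

## Logic of the disconnections

**20 to 7 + 18 (through 19).** The C7–C8 bond is cut and the C5=C6 double bond is folded back into the furan ring of 7. In one sentence: 20 is made by an ε-selective, catalyst-controlled Michael addition of 7 to 18. This cut removes the stereocentre, the ylidene geometry and the fragment union at once, and leaves two achiral precursors. The forward step must attack through C7 and not C3 or C5, must give Z at C5=C6, must select one face at C7, and must touch only the unsubstituted vinyl terminus of 18.

**7 to 6.** The O–Si bond and the C6=C7 bond are removed (C7–H restored). 6 is a stable, storable lactone, while 7 is made just before use. The forward step must remove the ε-hydrogen and give the E-propenyl group.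

**6 to 2 + 3 (through 5 and 4), and 2 to 1.** The C5=C6 π bond is cut by elimination and the C5–C6 σ bond by a vinylogous aldol addition. This reaches a commercial butenolide and a three-carbon aldehyde. No stereochemical demand arises, because every stereo-element of 4 and 6 is erased in 7.

**18 to 15 + 16 (through 17).** The C9–C10 bond is cut, with a change of oxidation level at C10. This exposes C10 as the aldehyde of an oxidised geranyl chain. The forward steps need only 1,2-addition and a neutral oxidation that spares the furan.

**15 to 13 (through 14).** The C10–O bonds are cut. 13 has the whole C11–C18 skeleton with both alkenes in place. The forward step must oxidise the E-methyl group of the terminal alkene only.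

**13 to 10 + 11 (through 12), and 10 to 8 (through 9).** The C17–C18 bond is cut between an allylic and a furylmethyl carbon. Both partners are one step from commercial materials. The forward step must couple at the primary allylic carbon without allylic transposition or loss of the E geometry.

## Other disconnections considered

**Alternative 1: the first that comes to mind.** Cut C5=C6 and, separately, C10–C11. The forward key step is a vinylogous Mukaiyama aldol addition of 2 to (2R)-4-(1,3-dioxolan-2-yl)-2-methylbutanal A1, followed by dehydration to (5Z)-5-[(2R)-4-(1,3-dioxolan-2-yl)-2-methylbutylidene]-3-methylfuran-2(5H)-one A2. Acetal hydrolysis, Nozaki–Hiyama–Kishi addition (CrCl2, catalytic NiCl2) of 3-[(3E,7E)-8-iodo-4-methylnona-3,7-dien-1-yl]furan A3 and oxidation would finish the route. The chosen plan is preferred on three grounds: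
- The stereocentre has to be made separately and carried as an α-branched aldehyde that can enolise, and the dehydration uses base just as C7–H becomes ε-acidic.
- Ylidene, stereocentre and fragment union are solved in three unrelated operations.
- A3 carries its handle on C11, which the geraniol skeleton (handle on C10) cannot supply, so the terpenoid half needs a de novo alkene synthesis. The step count roughly doubles.

A shorter variant of this logic is held in reserve as the fallback for step 11.

**Alternative 2: C7–C8 with C7 as the electrophile.** The forward key step is an enantioconvergent Negishi coupling (NiCl2·glyme, chiral pybox ligand) of racemic (5Z)-5-(2-chloropropylidene)-3-methylfuran-2(5H)-one A4 with commercial [2-(1,3-dioxolan-2-yl)ethyl]zinc bromide, to give A2. It is a known reaction type for secondary allylic chlorides and funnels both enantiomers of A4. The chosen plan is preferred because: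
- The allyl radical from A4 is delocalised over C5–C7 and into the lactone, so coupling at C7 rather than C5 and the selectivity on an enol lactone are open questions, and A4 should ionise easily.
- The zinc partner delivers C8–C10 as a masked aldehyde, so the plan rejoins Alternative 1 at A2 and inherits A3 and two redox steps at C10.

The chosen step makes the same bond with the opposite polarity and uses 18, which is two steps from 15.

**Alternative 3: C9–C10 from two electrophiles.** The forward key step is a reductive acylation (NiCl2·glyme, 4,4′-di-tert-butyl-2,2′-bipyridine, manganese powder) of (5Z)-5-[(2R)-4-iodo-2-methylbutylidene]-3-methylfuran-2(5H)-one A5 with (2E,6E)-9-(furan-3-yl)-2,6-dimethylnona-2,6-dienoyl chloride A6. It would give the ketone directly and use the geraniol-derived half. The chosen plan is preferred because: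
- C7 and the ylidene still have to be built beforehand in a separate sequence of the Alternative 1 kind.
- An enoyl chloride at low-valent nickel is open to decarbonylation and conjugate reduction.

The chosen plan moves the union one bond to the left, where the C–C bond formation also creates the stereocentre and the ylidene.

Key step: step 11

## Steps

**Step 1**
Reactants: 1 3-methylfuran-2(5H)-one
Product: 2 tert-butyldimethyl[(3-methylfuran-2-yl)oxy]silane
Conditions: TBSOTf (1.1 equiv), Et3N (1.3 equiv), CH2Cl2, 0 °C
Reagents that add atoms: tert-butyldimethylsilyl trifluoromethanesulfonate, CC(C)(C)[Si](C)(C)OS(=O)(=O)C(F)(F)F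
Why: Soft enolisation: O-silylation of the lactone carbonyl followed by loss of a C5 proton gives the aromatic 2-silyloxyfuran (silyl dienol ether formation).

**Step 2**
Reactants: 2 tert-butyldimethyl[(3-methylfuran-2-yl)oxy]silane; 3 propanal
Product: 4 5-(1-hydroxypropyl)-3-methylfuran-2(5H)-one (racemic mixture of diastereomers)
Conditions: BF3·OEt2 (1.1 equiv), CH2Cl2, −78 °C; then aq NaHCO3
Reagents that add atoms: none
Why: Vinylogous Mukaiyama aldol addition, which should occur at C5 of the silyloxyfuran; both new stereocentres are erased in steps 3 and 4, so no control is needed.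

**Step 3**
Reactants: 4 5-(1-hydroxypropyl)-3-methylfuran-2(5H)-one
Product: 6 (5Z)-3-methyl-5-propylidenefuran-2(5H)-one, via 1-(4-methyl-5-oxo-2,5-dihydrofuran-2-yl)propyl methanesulfonate 5 (not isolated)
Conditions: MsCl (1.3 equiv), Et3N (4 equiv), CH2Cl2, 0 °C to rt
Reagents that add atoms: methanesulfonyl chloride, CS(=O)(=O)Cl (enters 5 only; none of its atoms remain in 6)
Why: Mesylation followed by E1cB elimination through the 2-furanolate (C5–H is the vinylogous acidic position). The Z isomer should predominate on thermodynamic grounds, and any E isomer converges in step 4.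

**Step 4**
Reactants: 6 (5Z)-3-methyl-5-propylidenefuran-2(5H)-one
Product: 7 tert-butyldimethyl({3-methyl-5-[(1E)-prop-1-en-1-yl]furan-2-yl}oxy)silane
Conditions: TBSOTf (1.2 equiv), Et3N (2 equiv), CH2Cl2, −20 to 0 °C; filtration through basic alumina under argon, used at once
Reagents that add atoms: tert-butyldimethylsilyl trifluoromethanesulfonate, CC(C)(C)[Si](C)(C)OS(=O)(=O)C(F)(F)F
Why: Soft enolisation to an extended silyl dienol ether: O-silylation places positive charge on C6, and Et3N removes the ε-hydrogen at C7 to restore the furan. The E-propenyl geometry should be favoured because the methyl group turns away from the ring in the deprotonation.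

**Step 5**
Reactants: 8 furan-3-ylmethanol
Product: 10 3-(chloromethyl)furan, via furan-3-ylmethyl methanesulfonate 9 (not isolated)
Conditions: MsCl (1.1 equiv), 2,4,6-collidine (1.2 equiv), LiCl (1.5 equiv), DMF, 0 °C
Reagents that add atoms: lithium chloride, [Li+].[Cl-]; methanesulfonyl chloride, CS(=O)(=O)Cl (enters 9 only)
Why: Mesylation and in situ SN2 displacement by chloride under non-acidic conditions that the furan tolerates. The chloride is kept cold and used without storage.

**Step 6**
Reactants: 10 3-(chloromethyl)furan; 11 geranyl chloride, (2E)-1-chloro-3,7-dimethylocta-2,6-diene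
Product: 13 dendrolasin, 3-[(3E)-4,8-dimethylnona-3,7-dien-1-yl]furan, via (furan-3-ylmethyl)magnesium chloride 12 (not isolated)
Conditions: Mg turnings, THF, 0 °C; then 11, Li2CuCl4 (3 mol %), THF, 0 °C
Reagents that add atoms: magnesium, [Mg] (enters 12 only)
Why: Kochi-type Li2CuCl4-catalysed coupling of a Grignard reagent with a primary allylic chloride. Attack should take place at the primary carbon (SN2), with retention of the E alkene.

**Step 7**
Reactants: 13 dendrolasin
Product: 14 (2E,6E)-9-(furan-3-yl)-2,6-dimethylnona-2,6-dien-1-ol
Conditions: SeO2 (0.3 equiv), t-BuOOH (2.5 equiv), salicylic acid (0.1 equiv), CH2Cl2, 0 °C to rt, stopped at partial conversion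
Reagents that add atoms: tert-butyl hydroperoxide, CC(C)(C)OO
Why: Riley allylic oxidation (ene reaction, then [2,3]-sigmatropic shift), which selects the E-methyl group of the more accessible terminal trisubstituted alkene. Any aldehyde 15 formed by over-oxidation converges in step 8.

**Step 8**
Reactants: 14 (2E,6E)-9-(furan-3-yl)-2,6-dimethylnona-2,6-dien-1-ol
Product: 15 (2E,6E)-9-(furan-3-yl)-2,6-dimethylnona-2,6-dienal
Conditions: MnO2 (excess), CH2Cl2, rt
Reagents that add atoms: none
Why: Chemoselective oxidation of an allylic alcohol under neutral heterogeneous conditions that leave the furan and the alkene geometry untouched.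

**Step 9**
Reactants: 15 (2E,6E)-9-(furan-3-yl)-2,6-dimethylnona-2,6-dienal; 16 vinylmagnesium bromide
Product: 17 (4E,8E)-11-(furan-3-yl)-4,8-dimethylundeca-1,4,8-trien-3-ol (racemic)
Conditions: THF, −78 °C; then pH 7 phosphate buffer
Reagents that add atoms: none
Why: 1,2-Addition of a Grignard reagent to an α-branched enal. The carbinol centre is removed in step 10, and the buffered quench protects the doubly allylic alcohol from ionisation.

**Step 10**
Reactants: 17 (4E,8E)-11-(furan-3-yl)-4,8-dimethylundeca-1,4,8-trien-3-ol
Product: 18 (4E,8E)-11-(furan-3-yl)-4,8-dimethylundeca-1,4,8-trien-3-one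
Conditions: MnO2 (excess), CH2Cl2, 0 °C to rt; filtered, concentrated cold, used directly
Reagents that add atoms: none
Why: Oxidation of a doubly allylic alcohol to the cross-conjugated divinyl ketone under neutral conditions. The vinyl ketone is not stored, because it is prone to polymerisation.

**Step 11**
Reactants: 7 tert-butyldimethyl({3-methyl-5-[(1E)-prop-1-en-1-yl]furan-2-yl}oxy)silane; 18 (4E,8E)-11-(furan-3-yl)-4,8-dimethylundeca-1,4,8-trien-3-one
Product: 20 psammocinin A1, (5Z)-5-[(2R,6E,10E)-13-(furan-3-yl)-2,6,10-trimethyl-5-oxotrideca-6,10-dien-1-ylidene]-3-methylfuran-2(5H)-one, via C10 tert-butyldimethylsilyl enol ether 19 (not isolated)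
Conditions: 7 (1.3 equiv), confined chiral BINOL-derived N-triflyl imidodiphosphorimidate (IDPi) acid (3 mol %), toluene, −78 °C; then 1 M aq HCl/THF, 0 °C
Reagents that add atoms: none
Why: Proposed new method: an ε-selective (bisvinylogous) Mukaiyama–Michael addition under silylium/chiral-counteranion catalysis: 7 silylates the acid to give the silylated catalyst, which transfers its silyl group to the carbonyl oxygen of 18; C7 of 7 then adds to the unsubstituted terminus C8 of the resulting 2-silyloxypentadienyl cation inside the chiral anion, and the silyl group on the lactone oxygen of the adduct returns to the anion, leaving 19, which aqueous acid protonates at C9. The closest known reaction types are the counteranion-directed bisvinylogous Mukaiyama aldol reaction of silyl trienolates, the hypervinylogous Mukaiyama aldol reaction of 5-alkenyl-2-silyloxyfurans (remote attack, Z-ylidene butenolides) and the counteranion-directed Mukaiyama–Michael addition; new are the vinyl ketone acceptor and a stereocentre that lies on the nucleophile alone. No ring is closed: the furan ring of 7 becomes the butenolide as C5=C6 forms. ε-Attack is expected because C3 and C5 of 7 are fully substituted, C7 is the unhindered terminus of the trienolate HOMO, and only ε-attack gives the fully conjugated dienoate. The Z geometry follows from the s-trans arrangement of C4=C5 and C6=C7 in 7 (C7 on the side of O1), which avoids the C4–H/C7–H clash of the s-cis rotamer. C7 is the only new stereocentre and is controlled by the catalyst: with the E-propenyl group and the s-trans rotamer fixed, its configuration depends only on which enantiotopic face of the planar furan-triene meets C8, and the confined anion, which covers one face of the bound cation and leaves one channel for the nucleophile, makes that choice; the catalyst enantiomer is selected in a first screen so that C7 is R. Chemoselectivity needs attack at C8 only and is secured by the unsubstituted vinyl terminus being far more electrophilic than the α,β-disubstituted terminus C12 and by 7 being orders of magnitude more nucleophilic than the 3-alkylfuran and the trisubstituted alkenes of 18. No base is present, so the ε-acidic C7–H of 20 is not touched and the configuration should persist through the mild acidic hydrolysis.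

## Compound list

1 | 3-methylfuran-2(5H)-one | CC1=CCOC1=O | starting material
2 | tert-butyldimethyl[(3-methylfuran-2-yl)oxy]silane | Cc1ccoc1O[Si](C)(C)C(C)(C)C | intermediate
3 | propanal | CCC=O | starting material
4 | 5-(1-hydroxypropyl)-3-methylfuran-2(5H)-one (racemic mixture of diastereomers) | CCC(O)C1OC(=O)C(C)=C1 | intermediate
5 | 1-(4-methyl-5-oxo-2,5-dihydrofuran-2-yl)propyl methanesulfonate | CCC(OS(C)(=O)=O)C1OC(=O)C(C)=C1 | intermediate (not isolated)
6 | (5Z)-3-methyl-5-propylidenefuran-2(5H)-one | CC1=C/C(=C/CC)OC1=O | intermediate
7 | tert-butyldimethyl({3-methyl-5-[(1E)-prop-1-en-1-yl]furan-2-yl}oxy)silane | C/C=C/c1cc(C)c(O[Si](C)(C)C(C)(C)C)o1 | intermediate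
8 | furan-3-ylmethanol | OCc1ccoc1 | starting material
9 | furan-3-ylmethyl methanesulfonate | CS(=O)(=O)OCc1ccoc1 | intermediate (not isolated)
10 | 3-(chloromethyl)furan | ClCc1ccoc1 | intermediate
11 | geranyl chloride, (2E)-1-chloro-3,7-dimethylocta-2,6-diene | CC(C)=CCC/C(C)=C/CCl | starting material
12 | (furan-3-ylmethyl)magnesium chloride | Cl[Mg]Cc1ccoc1 | intermediate (not isolated)
13 | dendrolasin, 3-[(3E)-4,8-dimethylnona-3,7-dien-1-yl]furan | CC(C)=CCC/C(C)=C/CCc1ccoc1 | intermediate
14 | (2E,6E)-9-(furan-3-yl)-2,6-dimethylnona-2,6-dien-1-ol | OC/C(C)=C/CC/C(C)=C/CCc1ccoc1 | intermediate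
15 | (2E,6E)-9-(furan-3-yl)-2,6-dimethylnona-2,6-dienal | O=C/C(C)=C/CC/C(C)=C/CCc1ccoc1 | intermediate
16 | vinylmagnesium bromide | C=C[Mg]Br | starting material
17 | (4E,8E)-11-(furan-3-yl)-4,8-dimethylundeca-1,4,8-trien-3-ol (racemic) | C=CC(O)/C(C)=C/CC/C(C)=C/CCc1ccoc1 | intermediate
18 | (4E,8E)-11-(furan-3-yl)-4,8-dimethylundeca-1,4,8-trien-3-one | C=CC(=O)/C(C)=C/CC/C(C)=C/CCc1ccoc1 | intermediate
19 | (5Z)-5-[(2R,6E,10E)-5-(tert-butyldimethylsilyloxy)-13-(furan-3-yl)-2,6,10-trimethyltrideca-4,6,10-trien-1-ylidene]-3-methylfuran-2(5H)-one (C9=C10 enol ether geometry not defined) | CC1=C/C(=C/[C@H](C)CC=C(O[Si](C)(C)C(C)(C)C)/C(C)=C/CC/C(C)=C/CCc2ccoc2)OC1=O | intermediate (not isolated)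
20 | psammocinin A1, (5Z)-5-[(2R,6E,10E)-13-(furan-3-yl)-2,6,10-trimethyl-5-oxotrideca-6,10-dien-1-ylidene]-3-methylfuran-2(5H)-one | CC1=C/C(=C/[C@H](C)CCC(=O)/C(C)=C/CC/C(C)=C/CCc2ccoc2)OC1=O | target

## Step count and least certain steps

Total step count: 11. Longest linear sequence: 7 steps (steps 5, 6, 7, 8, 9, 10, 11, from 8 to 20). The left half takes 5 steps (1, 2, 3, 4, 11).

**Step 11 (key step, Proposed new method).** Several things may go wrong:
- attack through C5 in place of C7;
- insufficient facial discrimination at C7, since the acceptor carries no stereogenic β-carbon;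
- acid-promoted Nazarov cyclisation or polymerisation of 18 before it is trapped;
- partial formation of the E-ylidene;
- erosion of the selectivity by any Z-propenyl isomer of 7.

The fallback uses known chemistry, sets out from 18 and returns at 20. Enamine-catalysed Michael addition of 3 to 18 [(S)-α,α-diphenylprolinol trimethylsilyl ether (10 mol %), catechol co-catalyst, CH2Cl2, 0 °C] should give (2R,6E,10E)-13-(furan-3-yl)-2,6,10-trimethyl-5-oxotrideca-6,10-dienal F1. The electrophile should add to the enamine face opposite the diarylmethyl group, and the antipodal catalyst is available should the sense be the reverse. BF3·OEt2-mediated vinylogous Mukaiyama aldol addition of 2 to the aldehyde group of F1 (CH2Cl2, −78 °C) should give 5-[(2R,6E,10E)-13-(furan-3-yl)-1-hydroxy-2,6,10-trimethyl-5-oxotrideca-6,10-dien-1-yl]-3-methylfuran-2(5H)-one F2 as a mixture of isomers at the two new centres. MsCl/Et3N (CH2Cl2, 0 °C) should convert it into (2R,6E,10E)-13-(furan-3-yl)-2,6,10-trimethyl-1-(4-methyl-5-oxo-2,5-dihydrofuran-2-yl)-5-oxotrideca-6,10-dien-1-yl methanesulfonate F3, which eliminates in the same flask to 20. The weak points of this fallback are the enolisable α-branched aldehyde and the base in the last operation.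

**Step 7.** Oxidative degradation of the furan, competing oxidation at the allylic positions of the internal C15=C16 alkene and over-oxidation may all lower the yield. The fallback sets out from 13 and returns at 15, bypassing 14. Cross-metathesis of 13 with methacrolein (second-generation Hoveyda–Grubbs catalyst, 5 mol %, CH2Cl2, 40 °C) should exchange the isopropylidene terminus for the E-2-methyl-enal. This is a formal allylic oxidation that needs no oxidant and relies on the isopropylidene group being the most accessible alkene. This fallback makes no new compound (entry F0).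

**Step 4.** Incomplete geometric control in the ε-deprotonation (Z-propenyl isomer) and hydrolysis of the electron-rich silyloxyfuran on handling are the likely failures. The fallback sets out from 2 and returns at 7. Lithiation of 2 at C5 (sec-BuLi, TMEDA, THF, −78 °C) and transmetalation with ZnCl2 should give chloro{5-[(tert-butyldimethylsilyl)oxy]-4-methylfuran-2-yl}zinc F4. Negishi coupling of F4 with commercial (E)-1-bromoprop-1-ene (Pd(PPh3)4, THF, rt) should install the propenyl group with retention of the E geometry.

**Step 6.** Wurtz-type homocoupling during formation of 12 and competing attack at the tertiary allylic terminus (SN2′) are the likely failures. The fallback sets out from 11 and 10 and returns at 13. Displacement of the chloride of 11 with sodium benzenesulfinate (DMF, rt) should give {[(2E)-3,7-dimethylocta-2,6-dien-1-yl]sulfonyl}benzene F5. Deprotonation (n-BuLi, THF, −78 °C) and alkylation with 10 should give 3-[(3E)-4,8-dimethyl-2-(phenylsulfonyl)nona-3,7-dien-1-yl]furan F6. Reductive desulfonylation (LiEt3BH, Pd(dppp)Cl2 catalyst, THF, 0 °C) should then give 13.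

## Further compounds

F1 | step 11 | (2R,6E,10E)-13-(furan-3-yl)-2,6,10-trimethyl-5-oxotrideca-6,10-dienal | O=C[C@H](C)CCC(=O)/C(C)=C/CC/C(C)=C/CCc1ccoc1
F2 | step 11 | 5-[(2R,6E,10E)-13-(furan-3-yl)-1-hydroxy-2,6,10-trimethyl-5-oxotrideca-6,10-dien-1-yl]-3-methylfuran-2(5H)-one | CC1=CC(OC1=O)C(O)[C@H](C)CCC(=O)/C(C)=C/CC/C(C)=C/CCc1ccoc1
F3 | step 11 | (2R,6E,10E)-13-(furan-3-yl)-2,6,10-trimethyl-1-(4-methyl-5-oxo-2,5-dihydrofuran-2-yl)-5-oxotrideca-6,10-dien-1-yl methanesulfonate | CC1=CC(OC1=O)C(OS(C)(=O)=O)[C@H](C)CCC(=O)/C(C)=C/CC/C(C)=C/CCc1ccoc1
F0 | step 7 | none | none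
F4 | step 4 | chloro{5-[(tert-butyldimethylsilyl)oxy]-4-methylfuran-2-yl}zinc | Cc1cc([Zn]Cl)oc1O[Si](C)(C)C(C)(C)C
F5 | step 6 | {[(2E)-3,7-dimethylocta-2,6-dien-1-yl]sulfonyl}benzene | CC(C)=CCC/C(C)=C/CS(=O)(=O)c1ccccc1
F6 | step 6 | 3-[(3E)-4,8-dimethyl-2-(phenylsulfonyl)nona-3,7-dien-1-yl]furan | CC(C)=CCC/C(C)=C/C(Cc1ccoc1)S(=O)(=O)c1ccccc1
A1 | alternative 1 | (2R)-4-(1,3-dioxolan-2-yl)-2-methylbutanal | O=C[C@H](C)CCC1OCCO1
A2 | alternative 1 | (5Z)-5-[(2R)-4-(1,3-dioxolan-2-yl)-2-methylbutylidene]-3-methylfuran-2(5H)-one | CC1=C/C(=C/[C@H](C)CCC2OCCO2)OC1=O
A3 | alternative 1 | 3-[(3E,7E)-8-iodo-4-methylnona-3,7-dien-1-yl]furan | I/C(C)=C/CC/C(C)=C/CCc1ccoc1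
A4 | alternative 2 | (5Z)-5-(2-chloropropylidene)-3-methylfuran-2(5H)-one (racemic) | CC1=C/C(=C/C(C)Cl)OC1=O
A5 | alternative 3 | (5Z)-5-[(2R)-4-iodo-2-methylbutylidene]-3-methylfuran-2(5H)-one | CC1=C/C(=C/[C@H](C)CCI)OC1=O
A6 | alternative 3 | (2E,6E)-9-(furan-3-yl)-2,6-dimethylnona-2,6-dienoyl chloride | O=C(Cl)/C(C)=C/CC/C(C)=C/CCc1ccoc1
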